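## Retrosynthetic overview

1. Quinone ⇐ (NH4)2Ce(NO3)6 oxidation of the hydroquinone dimethyl ether; CO2H ⇐ methyl ester.
2. C13–CH3 (axial, α) ⇐ light-driven Ir/Ni deoxygenative methylation of a C13 alcohol, the C–C bond being made on the open α face.
3. C14–C15 (quaternary C14) and C8–H ⇐ one-pot cathodic reductive benzylation of a ring B/ring C enone with a benzyl bromide.
4. Ring C ⇐ Robinson annulation with ethyl vinyl ketone on a verbenone-derived ketone (sets C9); isopropylidene ⇐ acid opening of the verbenone cyclobutane (C7–C4) after the annulation.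
5. Propanoic chain and C10 ⇐ vinylogous aldol of (1R,5R)-verbenone with glyoxylic acid, then hydrogenation. Ring order: ring B is bought (six-membered ring of verbenone), ring C is annulated, the cyclobutane is opened, the arene ring is bought.

Locants used: C3 = carboxyl carbon, C2 and C1 = chain CH2 groups, C10 = ring carbon carrying the chain, C5 = ring carbon carrying C4 (CMe2), then C6, C7, C8 (ring-fusion CH), C9 (ring-fusion C–CH3), C11, C12, C13 (CH–CH3), C14 (C–CH3 and C15H2–aryl). β = the face syn to the CMe2 bridge of verbenone, which becomes the face of the C9 methyl group; α = the other face.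

Assumption: (1R,5R)-(+)-verbenone is taken as purchasable (it is also one oxidation away from (+)-α-pinene).

## Route

Step 1
Reactants: 1 (1R,5R)-(+)-verbenone; 2 glyoxylic acid (monohydrate)
Product: 3 (E)-dienoic acid (C1 methyl of 1 turned into CH=CH–CO2H)
Conditions: KOH (3 equiv), MeOH/H2O, 0 → 60 °C; then aq. HCl
Reagents that add atoms: none
Why: Vinylogous aldol condensation, in which the extended dienolate of 1 (only the C1 methyl is enolisable) adds through its γ-carbon to the non-enolisable aldehyde under equilibrating base and dehydrates irreversibly to the (E)-dienoic acid, leaving the bridgehead stereocentres untouched.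

Step 2
Reactants: 3 (E)-dienoic acid
Product: 4 saturated keto acid (C10 chain β, 10α-H)
Conditions: H2 (1 atm), 10% Pd/C, EtOAc, 23 °C
Reagents that add atoms: none
Why: Heterogeneous catalytic hydrogenation of both conjugated C=C bonds, with hydrogen delivered to the ring alkene from the face opposite the CMe2 bridge (as in verbenone → cis-verbanone), which sets C10 with H α and the chain β.

Step 3
Reactants: 4 saturated keto acid
Product: 5 9-methyl keto methyl ester (9α-CH3 major)
Conditions: LiN(i-Pr)2 (2.1 equiv), THF, −78 °C; MeI (4 equiv), −78 → 0 °C; then DMF, 23 °C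
Reagents that add atoms: iodomethane CI
Why: Enolate alkylation plus carboxylate O-alkylation, the dianion (carboxylate and the only possible ketone enolate, C8–C9) being C-methylated anti to the CMe2 bridge and the lithium carboxylate then esterified by excess MeI in DMF; the C9 configuration does not matter because C9 is re-enolised in step 4.

Step 4
Reactants: 5 9-methyl keto methyl ester; 6 ethyl vinyl ketone
Product: 8 tricyclic enone ester (9β-CH3, cyclobutane intact), via Michael adduct 7 (not isolated)
Conditions: NaOMe (0.3 equiv), MeOH, 0 → 23 °C; then 65 °C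
Reagents that add atoms: none
Why: Robinson annulation, in which the C9 enolate adds to 6 on the α face (anti to the CMe2 bridge and trans to the C10 chain, as known for 3-methylnopinone), fixing quaternary C9 with its methyl β and cis to the chain, after which the ethyl-ketone CH2 condenses with the C8 carbonyl to close ring C as the C14-methyl enone.

Step 5
Reactants: 8 tricyclic enone ester
Product: 10 bicyclic isopropylidene enone ester, via tertiary chloride 9 (not isolated)
Conditions: HCl (g), AcOH, 20 °C; then NaOAc, AcOH, 100 °C
Reagents that add atoms: none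
Why: Acid-induced cyclobutane fragmentation followed by E1 dehydrochlorination, O-protonation making C8 cationic so that the strained allylic C7–C4 bond breaks to the tertiary C4 cation (held as chloride 9, the known behaviour of nopinone-derived annulated enones) and buffered loss of HCl then giving the more substituted (Zaitsev) C5=C4 isopropylidene, with C9 and C10 untouched.

Step 6
Reactants: 11 2,6-dimethylhydroquinone
Product: 12 1,4-dimethoxy-2,6-dimethylbenzene
Conditions: MeI, K2CO3, acetone, 56 °C
Reagents that add atoms: iodomethane CI
Why: Williamson ether synthesis on both phenolic oxygens, run under nitrogen to avoid quinone formation.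

Step 7
Reactants: 12 1,4-dimethoxy-2,6-dimethylbenzene
Product: 13 1-(bromomethyl)-2,5-dimethoxy-3-methylbenzene
Conditions: NBS (1.0 equiv), AIBN (cat.), PhCF3, 80 °C
Reagents that add atoms: N-bromosuccinimide O=C1CCC(=O)N1Br
Why: Wohl–Ziegler radical benzylic bromination, the two methyl groups being equivalent so that one equivalent of NBS gives the monobromide as the main product.

Step 8
Reactants: 10 bicyclic isopropylidene enone ester; 13 1-(bromomethyl)-2,5-dimethoxy-3-methylbenzene
Product: 15 benzylated trans-decalone ester, via lithium enolate 14 (not isolated)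
Conditions: undivided cell, Mg anode, stainless-steel cathode, LiBr (0.3 M), t-BuOH (1.0 equiv), THF, −20 °C, 5 mA cm−2, 2.2 F mol−1; current off, electrodes out; 13 (1.2 equiv), −20 → 20 °C
Reagents that add atoms: none
Why: Proposed new method: cathodic two-electron, one-proton reduction of the enone gives lithium enolate 14 regiospecifically (the radical anion is protonated at C8 on the α face to give the trans ring fusion, hydrodimerisation is blocked because the β-carbon C8 is fully substituted, and the ester is not reduced at the enone potential), and 14 is benzylated in the same cell on the α face anti to the axial C9 methyl to form C14–C15 and the quaternary C14 with its methyl β, the closest known reaction types being the Li/NH3 (Stork) reductive alkylation of enones and electrochemical Birch-type reductions in LiBr/THF.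

Step 9
Reactants: 15 benzylated trans-decalone ester
Product: 16 C13 alcohol (13β-OH major)
Conditions: NaBH4, MeOH/THF, 0 → 23 °C
Reagents that add atoms: none
Why: Borohydride reduction of the ketone (the ester is inert), hydride arriving axially from the α face to give mainly the equatorial 13β-alcohol, whose configuration is lost again in the radical step that follows.

Step 10
Reactants: 16 C13 alcohol
Product: 18 13α-methyl seco-ester dimethyl ether, via benzoxazoline adduct 17 (not isolated)
Conditions: 5,7-di-tert-butyl-3-phenylbenzoxazolium tetrafluoroborate (1.2 equiv), pyridine, t-BuOMe, 23 °C; then CH3Br (3 equiv), [Ir(ppy)2(dtbbpy)]PF6 (1 mol%; ppy = 2-phenylpyridinato, dtbbpy = 4,4'-di-tert-butyl-2,2'-bipyridine), NiBr2(dtbbpy) (5 mol%), quinuclidine (1.5 equiv), DMA, 450 nm LEDs, 23 °C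
Reagents that add atoms: bromomethane CBr
Why: Metallaphotoredox deoxygenative C(sp3)–C(sp3) cross-coupling, in which photo-oxidation of adduct 17 and β-scission release the secondary C13 radical, which is captured by the methylnickel species and coupled on the α face (axial bond formation anti to the adjacent axial C14 methyl), giving the axial 13α-methyl group that hydrogenation of a C13 alkene would not give.

Step 11
Reactants: 18 13α-methyl seco-ester dimethyl ether
Product: 20 target quinone acid CNP0271365.1, via seco-acid dimethyl ether 19 (not isolated)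
Conditions: LiOH, dioxane/H2O, 40 °C; then aq. HNO3 to pH 3, (NH4)2Ce(NO3)6 (2.5 equiv), MeCN/H2O, 0 °C
Reagents that add atoms: lithium hydroxide [Li+].[OH-]; water O
Why: Ester saponification followed by ceric ammonium nitrate oxidative demethylation of the 1,4-dimethoxyarene to the 1,4-benzoquinone (the quinone oxygens come from water), the arene being oxidised well before the tetrasubstituted alkene and no stereocentre being touched.

## Compound list

1 | (1R,5R)-(+)-verbenone (4,6,6-trimethylbicyclo[3.1.1]hept-3-en-2-one) | CC1=CC(=O)[C@@H]2C[C@H]1C2(C)C | starting material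
2 | glyoxylic acid (used as monohydrate) | O=CC(=O)O | starting material
3 | (E)-dienoic acid: 1 with its C1 methyl turned into CH=CH–CO2H, bridgeheads as in 1 | OC(=O)/C=C/C1=CC(=O)[C@@H]2C[C@H]1C2(C)C | intermediate
4 | saturated keto acid: C8 ketone, C10 carrying CH2CH2CO2H on the β face (syn to the CMe2 bridge), 10α-H | OC(=O)CC[C@H]1CC(=O)[C@@H]2C[C@H]1C2(C)C | intermediate
5 | methyl ester of 4 with a 9α-methyl group (anti to the CMe2 bridge; major epimer) | COC(=O)CC[C@H]1[C@H](C)C(=O)[C@@H]2C[C@H]1C2(C)C | intermediate
6 | ethyl vinyl ketone (pent-1-en-3-one) | CCC(=O)C=C | starting material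
7 | Michael adduct: C9 carries β-CH3 and α-CH2CH2COCH2CH3 | COC(=O)CC[C@H]1[C@](C)(CCC(=O)CC)C(=O)[C@@H]2C[C@H]1C2(C)C | intermediate
8 | tricyclic enone ester: ring C enone (C13=O, C14–CH3, C14=C8), 9β-CH3, 10α-H, CMe2 bridge C5–C7 intact | COC(=O)CC[C@H]1[C@]2(C)CCC(=O)C(C)=C2[C@@H]3C[C@H]1C3(C)C | intermediate
9 | tertiary chloride: C7–C4 bond of 8 cleaved, C7H2, C5 carrying β-CMe2Cl (5α-H) | COC(=O)CC[C@H]1[C@]2(C)CCC(=O)C(C)=C2CC[C@H]1C(C)(C)Cl | intermediate
10 | bicyclic enone ester: C5=C4Me2 isopropylidene, 9β-CH3, 10α-H (chain β), C13 enone | COC(=O)CC[C@H]1[C@]2(C)CCC(=O)C(C)=C2CCC1=C(C)C | intermediate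
11 | 2,6-dimethylhydroquinone | Cc1cc(O)cc(C)c1O | starting material
12 | 1,4-dimethoxy-2,6-dimethylbenzene | COc1cc(C)c(OC)c(C)c1 | intermediate
13 | 1-(bromomethyl)-2,5-dimethoxy-3-methylbenzene | COc1cc(C)c(OC)c(CBr)c1 | intermediate
14 | lithium C13–C14 enolate of the trans-fused decalin (8α-H, 9β-CH3) | [Li+].[O-]C1=C(C)[C@H]2CCC(=C(C)C)[C@@H](CCC(=O)OC)[C@]2(C)CC1 | intermediate
15 | benzylated trans-decalone ester: 14β-CH3, 14α-CH2Ar (Ar = 2,5-dimethoxy-3-methylphenyl), 8α-H, C13 ketone | COc1cc(C)c(OC)c(C[C@]2(C)[C@H]3CCC(=C(C)C)[C@@H](CCC(=O)OC)[C@]3(C)CCC2=O)c1 | intermediate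
16 | C13 alcohol of 15 (13β-OH, equatorial; major epimer) | COc1cc(C)c(OC)c(C[C@]2(C)[C@H]3CCC(=C(C)C)[C@@H](CCC(=O)OC)[C@]3(C)CC[C@H]2O)c1 | intermediate
17 | benzoxazoline adduct: 16 bound through its C13 oxygen to C2 of 5,7-di-tert-butyl-3-phenyl-2,3-dihydrobenzoxazole | COc1cc(C)c(OC)c(C[C@]2(C)[C@H]3CCC(=C(C)C)[C@@H](CCC(=O)OC)[C@]3(C)CC[C@H]2OC4Oc5c(C(C)(C)C)cc(C(C)(C)C)cc5N4c6ccccc6)c1 | intermediate
18 | 13α-methyl seco-ester dimethyl ether (methyl ester and hydroquinone dimethyl ether of the target) | COc1cc(C)c(OC)c(C[C@]2(C)[C@H]3CCC(=C(C)C)[C@@H](CCC(=O)OC)[C@]3(C)CC[C@@H]2C)c1 | intermediate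
19 | seco-acid dimethyl ether (free acid of 18) | COc1cc(C)c(OC)c(C[C@]2(C)[C@H]3CCC(=C(C)C)[C@@H](CCC(=O)O)[C@]3(C)CC[C@@H]2C)c1 | intermediate
20 | target CNP0271365.1: (8R,9R,10S,13S,14S) seco-acid carrying the 6-methyl-1,4-benzoquinon-2-ylmethyl group on C14 | CC1=CC(=O)C=C(C[C@]2(C)[C@H]3CCC(=C(C)C)[C@@H](CCC(=O)O)[C@]3(C)CC[C@@H]2C)C1=O | target

## Step count and weak points

Total steps: 11. Longest linear sequence: 9 (steps 1–5 and 8–11).

Most likely to fail, first: step 5. The E1 loss of HCl may give the isopropenyl isomer or move the alkene into ring B instead of giving the exocyclic tetrasubstituted C5=C4 alkene. Fallback, setting out from 8 and coming back at 10: 8 is opened with HCl in AcOH as before, but chloride 9 is isolated and eliminated under kinetic E2 conditions (DBU, toluene, 80 °C) to the isopropenyl enone ester F1; any 10 formed alongside is carried along. The mixture is then treated with Co(salen)Cl (2 mol%; salen = N,N'-ethylenebis(salicylideneiminato)) and PhSiH3 (4 mol%) in benzene at 23 °C. This cobalt hydride hydrogen-atom-transfer isomerisation moves the 1,1-disubstituted alkene to the tetrasubstituted C5=C4 position and stops there, giving 10 without cationic intermediates.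

Second: step 8, the proposed new step. The electrogenerated enolate may be protonated or may equilibrate before it is benzylated, and magnesium ions from the anode may slow the alkylation. Fallback with known chemistry, setting out from 10 (with 13) and coming back at 15: classical dissolving-metal reductive alkylation. Lithium (2.2 equiv) in NH3/THF at −78 °C with t-BuOH (1.0 equiv) is titrated to a faint persistent blue so that the methyl ester is spared, and 13 is then added to the lithium enolate at −33 °C. The stereochemical outcome at C8 and C14 is the one established for such enones, and no new compound is involved.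

Third: step 10. The hindered, neopentyl-type C13 radical may be reduced to C13–H or may add to the neighbouring arene faster than nickel captures it, and the α-face preference is argued, not proven. Fallback, setting out from 15 and coming back at 18: ketone 15 is converted with KN(SiMe3)2 and PhNTf2 (THF, −78 °C) into the C12=C13 enol triflate F2. F2 is reduced with Pd(OAc)2, PPh3, n-Bu3N and HCO2H (DMF, 60 °C) to the C12=C13 alkene F3. F3 is hydromethylated by iron hydride hydrogen-atom transfer (Fe(acac)3, PhSiH3, MeOH/THF) in the presence of formaldehyde 2,4,6-trimethylbenzenesulfonylhydrazone: hydrogen adds to the less hindered C12, and the C13 radical adds to the hydrazone carbon from the α face to give the sulfonylhydrazide F4. Warming F4 in methanol at 60 °C expels sulfinate and dinitrogen and leaves the 13α-methyl group of 18.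

## Further compounds

F1 | step 5 | isopropenyl enone ester (5β-isopropenyl, 5α-H isomer of 10) | COC(=O)CC[C@H]1[C@]2(C)CCC(=O)C(C)=C2CC[C@H]1C(C)=C
F0 | step 8 | none | none
F2 | step 10 | C12=C13 enol triflate of 15 | COc1cc(C)c(OC)c(C[C@]2(C)[C@H]3CCC(=C(C)C)[C@@H](CCC(=O)OC)[C@]3(C)CC=C2OS(=O)(=O)C(F)(F)F)c1
F3 | step 10 | C12=C13 alkene (15 without the C13 oxygen) | COc1cc(C)c(OC)c(C[C@]2(C)[C@H]3CCC(=C(C)C)[C@@H](CCC(=O)OC)[C@]3(C)CC=C2)c1
F4 | step 10 | 13α-CH2–NH–NH–SO2(2,4,6-trimethylphenyl) sulfonylhydrazide | COc1cc(C)c(OC)c(C[C@]2(C)[C@H]3CCC(=C(C)C)[C@@H](CCC(=O)OC)[C@]3(C)CC[C@@H]2CNNS(=O)(=O)c4c(C)cc(C)cc4C)c1
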